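**Plan**

Ring numbering used below: C1 bears the butenoic acid arm, C2 is the ketone, C3 bears the heptenyl chain, C4 bears CH2OH, C5 and C6 are the carbinols.
Retrosynthetic cuts, in order: the C3–heptenyl bond (Stille coupling on a 3-iodoenone); the C=C of the arm (Wittig on a lactol that ties the C6 oxygen to the first two arm carbons); ring bond C5–C6; the bond joining the two five-membered rings of a 4-(furan-2-yl)butenolide (Suzuki coupling).
Enabling feature: C6, its oxygen, C1 and the first two arm carbons fold into a butenolide whose γ-carbon (C6) is a vinylogous donor, while C2(=O)–C3=C4–C5 is a (Z)-4-oxo-enal, that is, an oxidatively opened furan whose aldehyde carbon is C5.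
Forward order: furan and butenolide are joined, the furan is opened, the cyclohexenone ring closes by C5–C6, the lactone is reduced and unfolded into the arm, then C3 is iodinated and coupled.
Stereochemistry: C5/C6 from the catalyst (absolute) and from allylic strain plus the planar lactone (cis); C1 from the cis ring fusion of the lactone on protonation; the side-chain carbinol from (R)-methyloxirane; both E-alkenes from the Wittig reaction and a syn-hydrostannation.

Key step: step 6

Assumption: the squaramide in step 6 is taken to induce the (7R,7aS) sense; this is to be checked on the first run (Mosher ester of 8), and the quinine-derived pseudo-enantiomer is used if the sense is opposite.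

**Route**

Step 1
Reactants: 1 furan-3-ylmethanol
Product: 2 (furan-3-ylmethoxy)tri(propan-2-yl)silane
Conditions: TIPSCl, imidazole, DMF, 0 °C to rt
Reagents that add atoms: chlorotri(propan-2-yl)silane, CC(C)[Si](Cl)(C(C)C)C(C)C
Why: Standard silylation of a primary alcohol, giving a bulky ether that shields the neighbouring furan α-position and should survive every step up to the final fluoride treatment.

Step 2
Reactants: 2 (furan-3-ylmethoxy)tri(propan-2-yl)silane
Product: 3 tri(propan-2-yl){[5-(4,4,5,5-tetramethyl-1,3,2-dioxaborolan-2-yl)furan-3-yl]methoxy}silane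
Conditions: [Ir(OMe)(cod)]2 (1.5 mol%), 4,4'-di-tert-butyl-2,2'-bipyridine (3 mol%), B2pin2 (1.0 equiv), hexane, rt
Reagents that add atoms: bis(pinacolato)diboron, CC1(C)OB(OC1(C)C)B1OC(C)(C)C(C)(C)O1
Why: Iridium-catalysed C–H borylation of a 3-substituted furan is sterically controlled and should go to the α-position remote from the CH2OTIPS group, which gives the 2,4-substitution pattern that directed lithiation would not.

Step 3
Reactants: 4 tetronic acid (4-hydroxyfuran-2(5H)-one)
Product: 5 4-bromofuran-2(5H)-one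
Conditions: (COBr)2, DMF (cat.), CH2Cl2, 0 °C to rt
Reagents that add atoms: oxalyl bromide, O=C(Br)C(=O)Br
Why: Vilsmeier-type activation of the vinylogous acid followed by addition–elimination of bromide replaces the enol OH by Br.

Step 4
Reactants: 3 furyl boronate; 5 4-bromofuran-2(5H)-one
Product: 6 4-[4-({[tri(propan-2-yl)silyl]oxy}methyl)furan-2-yl]furan-2(5H)-one
Conditions: PdCl2(PPh3)2 (5 mol%), CsF, BnEt3NCl (cat.), toluene/H2O, rt to 40 °C
Reagents that add atoms: none
Why: Suzuki–Miyaura coupling in which the vinylogous acyl bromide undergoes fast oxidative addition and the mild fluoride base should spare the base-sensitive butenolide.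

Step 5
Reactants: 6 furyl butenolide
Product: 7 (2Z)-4-oxo-4-(5-oxo-2,5-dihydrofuran-3-yl)-2-({[tri(propan-2-yl)silyl]oxy}methyl)but-2-enal
Conditions: dimethyldioxirane (1.1 equiv, acetone solution), acetone, −40 to 0 °C; evaporate and use at once
Reagents that add atoms: dimethyldioxirane, CC1(C)OO1
Why: Oxidative ring opening of a furan (epoxidation of the more electron-rich C4–C5 bond, then ring opening) gives the cis-ene-dicarbonyl compound, so the Z geometry comes from the ring, and the neutral conditions should prevent a premature, uncatalysed cyclisation.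

Step 6
Reactants: 7 (Z)-4-oxo-enal butenolide
Product: 9 (7R,7aS)-7-{[tert-butyl(dimethyl)silyl]oxy}-6-({[tri(propan-2-yl)silyl]oxy}methyl)-7,7a-dihydro-1-benzofuran-2,4-dione, via hydroxy butenolide 8 (not isolated)
Conditions: bifunctional squaramide of 9-amino-9-deoxy-epi-quinidine and 3,5-bis(trifluoromethyl)aniline (10 mol%), toluene (0.01 M), −40 °C; then 2,6-lutidine, TBSOTf, −78 °C
Reagents that add atoms: tert-butyldimethylsilyl trifluoromethanesulfonate, CC(C)(C)[Si](C)(C)OS(=O)(=O)C(F)(F)F
Why: Proposed new method: the quinuclidine nitrogen of the catalyst removes one of the two enantiotopic γ-hydrogens at C6, the furanolate stays ion-paired while the squaramide N–H bonds activate the C5 aldehyde, C6 adds to C5 (intramolecular direct vinylogous aldol addition), and the aldol is silylated in the same flask so that neither retro-aldol cleavage nor dehydration to a phenol can follow. The closest known reaction type is the tertiary amine–squaramide (or thiourea) catalysed direct vinylogous aldol addition of furan-2(5H)-ones to aldehydes, here run as a ring closure. The six-membered carbocycle closes in a 6-(enolendo)-exo-trig mode, with the donor C1=C6 bond of the furanolate inside and the aldehyde oxygen outside the new ring. The configuration at C6, and with it the absolute sense, is set by the face of the planar furanolate left open by the chiral ion pair; the configuration at C5 relative to C6 is set by the substrate, because the lactone oxygen lies in the butenolide plane and ends pseudo-equatorial, whereas the C5–O bond turns out of the C3=C4 plane to avoid allylic 1,2-strain with the CH2OTIPS group on C4 and ends pseudo-axial, which is the cis arrangement. The step needs γ- over α-attack of the furanolate (both would close a six-membered ring), which the larger orbital coefficient at the γ-carbon and the conjugated butenolide restored only by γ-attack should secure. It also needs the Z geometry of the 4-oxo-enal, which the furan delivers and which, if partly lost, should be re-established by reversible conjugate addition of the amine, so that both alkene isomers drain into the same product.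

Step 7
Reactants: 9 silylated dienone lactone
Product: 10 (3aR,7R,7aS)-7-{[tert-butyl(dimethyl)silyl]oxy}-6-({[tri(propan-2-yl)silyl]oxy}methyl)-3,3a,7,7a-tetrahydro-1-benzofuran-2,4-dione
Conditions: Zn dust, AcOH/THF, 0 °C
Reagents that add atoms: none
Why: Dissolving-metal reduction of the ene-1,4-dicarbonyl unit (ketone–C=C–lactone carbonyl) should leave the simple enone C3=C4 alone, and protonation of the enol at C1 on the convex face gives the cis-fused lactone (also the thermodynamic fusion, C1 being α to the ketone), which places the arm cis to the C6 oxygen; β-elimination of the lactone oxygen is disfavoured because the C6–O bond lies in the nodal plane of the enol.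

Step 8
Reactants: 10 cis-fused keto lactone
Product: 11 (3aS,7R,7aS)-7-{[tert-butyl(dimethyl)silyl]oxy}-6-({[tri(propan-2-yl)silyl]oxy}methyl)-2,3,3a,4,7,7a-hexahydro-1-benzofuran-2,4-diol (epimers at C2 and C4, used as such)
Conditions: i-Bu2AlH (3.5 equiv), CH2Cl2, −78 °C; aq. potassium sodium tartrate
Reagents that add atoms: none
Why: Hydride reduction at −78 °C stops the lactone at the lactol and reduces the ketone in 1,2-fashion to the allylic alcohol, which is restored in step 11, so both epimer mixtures converge later.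

Step 9
Reactants: 12 tert-butyl 2-bromopropanoate
Product: 14 tert-butyl 2-(triphenylphosphoranylidene)propanoate, via phosphonium bromide 13 (not isolated)
Conditions: PPh3, toluene, 80 °C; then aq. NaOH, CH2Cl2, rt
Reagents that add atoms: triphenylphosphine, c1ccc(cc1)P(c1ccccc1)c1ccccc1
Why: SN2 quaternisation of the phosphine by the α-bromo ester and deprotonation of the acidic phosphonium salt give the stabilised ylide.

Step 10
Reactants: 11 lactol; 14 ylide
Product: 15 tert-butyl (2E)-4-[(1S,5R,6S)-5-{[tert-butyl(dimethyl)silyl]oxy}-2,6-dihydroxy-4-({[tri(propan-2-yl)silyl]oxy}methyl)cyclohex-3-en-1-yl]-2-methylbut-2-enoate (epimers at C2)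
Conditions: toluene, 90 °C
Reagents that add atoms: none
Why: Wittig olefination of the lactol through its open hydroxy aldehyde form with a stabilised α-methyl ylide should give the E-trisubstituted enoate and free the C6 hydroxyl, the neutral medium avoiding oxa-Michael addition.

Step 11
Reactants: 15 diol ester
Product: 16 tert-butyl (2E)-4-[(1R,5R,6S)-5-{[tert-butyl(dimethyl)silyl]oxy}-6-hydroxy-2-oxo-4-({[tri(propan-2-yl)silyl]oxy}methyl)cyclohex-3-en-1-yl]-2-methylbut-2-enoate
Conditions: MnO2 (activated, excess), CH2Cl2, rt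
Reagents that add atoms: none
Why: MnO2 oxidises only the allylic alcohol at C2 and leaves the non-allylic C6 hydroxyl, so both C2 epimers converge on one enone under neutral conditions that do not touch C1.

Step 12
Reactants: 16 enone ester
Product: 17 tert-butyl (2E)-4-[(1R,5R,6S)-5-{[tert-butyl(dimethyl)silyl]oxy}-6-hydroxy-3-iodo-2-oxo-4-({[tri(propan-2-yl)silyl]oxy}methyl)cyclohex-3-en-1-yl]-2-methylbut-2-enoate
Conditions: I2, pyridine, CH2Cl2, 0 °C to rt
Reagents that add atoms: iodine, II
Why: α-Iodination of an enone by conjugate addition of pyridine, iodination of the enolate and elimination (Morita–Baylis–Hillman-type sequence) can act only at C3, the sole enone α-CH, since the arm enoate carries a methyl group at its α-carbon.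

Step 13
Reactants: 18 (4-bromobut-1-yn-1-yl)trimethylsilane; 19 (R)-2-methyloxirane
Product: 21 (2R)-7-(trimethylsilyl)hept-6-yn-2-ol, via Grignard reagent 20 (not isolated)
Conditions: Mg, THF, rt; then 19, CuI (10 mol%), THF, −30 °C; aq. NH4Cl
Reagents that add atoms: none
Why: Copper-catalysed Grignard opening of the epoxide at its unsubstituted carbon does not touch the stereocentre, so the R configuration is carried over from the epoxide.

Step 14
Reactants: 21 silyl alkynol
Product: 22 tert-butyl(dimethyl){[(2R)-7-(trimethylsilyl)hept-6-yn-2-yl]oxy}silane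
Conditions: TBSCl, imidazole, DMF, rt
Reagents that add atoms: tert-butyl(chloro)dimethylsilane, CC(C)(C)[Si](C)(C)Cl
Why: Standard silylation of a secondary alcohol, chosen so that this group leaves together with the other silyl ethers in the last step.

Step 15
Reactants: 22 bis-silyl compound
Product: 23 tert-butyl[(2R)-hept-6-yn-2-yloxy]dimethylsilane
Conditions: K2CO3 (cat.), MeOH, rt
Reagents that add atoms: none
Why: Methoxide cleaves the C(sp)–Si bond selectively while the O-silyl ether is stable under these conditions.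

Step 16
Reactants: 23 terminal alkyne
Product: 24 tert-butyl(dimethyl){[(2R,6E)-7-(tributylstannyl)hept-6-en-2-yl]oxy}silane
Conditions: Bu3SnH, Pd2(dba)3 (1 mol%), tricyclohexylphosphonium tetrafluoroborate (4 mol%), i-Pr2NEt, CH2Cl2, 0 °C
Reagents that add atoms: tributyltin hydride, CCCC[SnH](CCCC)CCCC
Why: Palladium-catalysed hydrostannation is a syn addition, and the bulky tricyclohexylphosphine ligand should direct tin to the terminal carbon, giving the E-1-stannylalkene.

Step 17
Reactants: 17 iodoenone; 24 vinylstannane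
Product: 25 tert-butyl (2E)-4-[(1R,5R,6S)-5-{[tert-butyl(dimethyl)silyl]oxy}-3-[(1E,6R)-6-{[tert-butyl(dimethyl)silyl]oxy}hept-1-en-1-yl]-6-hydroxy-2-oxo-4-({[tri(propan-2-yl)silyl]oxy}methyl)cyclohex-3-en-1-yl]-2-methylbut-2-enoate
Conditions: Pd2(dba)3 (5 mol%), AsPh3, CuI, NMP, rt
Reagents that add atoms: none
Why: Stille coupling of an α-iodoenone with an alkenylstannane proceeds with retention of alkene geometry under neutral conditions that the β-hydroxy ketone should tolerate, the arsine ligand and CuI speeding up transmetalation.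

Step 18
Reactants: 25 fully protected ester
Product: 26 (2E)-4-[(1R,5R,6S)-5-{[tert-butyl(dimethyl)silyl]oxy}-3-[(1E,6R)-6-{[tert-butyl(dimethyl)silyl]oxy}hept-1-en-1-yl]-6-hydroxy-2-oxo-4-({[tri(propan-2-yl)silyl]oxy}methyl)cyclohex-3-en-1-yl]-2-methylbut-2-enoic acid
Conditions: CF3CO2H/CH2Cl2 (1:4), 0 °C
Reagents that add atoms: none
Why: Acidolysis of the tert-butyl ester (loss of 2-methylpropene) avoids base, the allylic C–O bonds at C5 and at the CH2O group should not ionise because the cations would be conjugated to the ketone in a destabilising sense, and any partly desilylated acid can be carried on since step 19 removes all silyl groups.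

Step 19
Reactants: 26 silylated acid
Product: 27 Pestallic acid I, (2E)-4-[(1R,5R,6S)-5,6-dihydroxy-3-[(1E,6R)-6-hydroxyhept-1-en-1-yl]-4-(hydroxymethyl)-2-oxocyclohex-3-en-1-yl]-2-methylbut-2-enoic acid
Conditions: HF·pyridine, pyridine/THF, 0 °C to rt
Reagents that add atoms: none
Why: Buffered fluoride cleaves the three silyl ethers without base, which should avoid retro-aldol cleavage and β-elimination/aromatisation of the β-hydroxy ketone.

**Compound list**

1 | furan-3-ylmethanol | OCc1ccoc1 | starting material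
2 | (furan-3-ylmethoxy)tri(propan-2-yl)silane | CC(C)[Si](OCc1ccoc1)(C(C)C)C(C)C | intermediate
3 | tri(propan-2-yl){[5-(4,4,5,5-tetramethyl-1,3,2-dioxaborolan-2-yl)furan-3-yl]methoxy}silane | CC(C)[Si](OCc1coc(B2OC(C)(C)C(C)(C)O2)c1)(C(C)C)C(C)C | intermediate
4 | tetronic acid (4-hydroxyfuran-2(5H)-one) | OC1=CC(=O)OC1 | starting material
5 | 4-bromofuran-2(5H)-one | BrC1=CC(=O)OC1 | intermediate
6 | 4-[4-({[tri(propan-2-yl)silyl]oxy}methyl)furan-2-yl]furan-2(5H)-one | O=C1C=C(c2cc(CO[Si](C(C)C)(C(C)C)C(C)C)co2)CO1 | intermediate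
7 | (2Z)-4-oxo-4-(5-oxo-2,5-dihydrofuran-3-yl)-2-({[tri(propan-2-yl)silyl]oxy}methyl)but-2-enal | O=C/C(CO[Si](C(C)C)(C(C)C)C(C)C)=C\C(=O)C1=CC(=O)OC1 | intermediate
8 | (7R,7aS)-7-hydroxy-6-({[tri(propan-2-yl)silyl]oxy}methyl)-7,7a-dihydro-1-benzofuran-2,4-dione (C7 = ring C5, C7a = ring C6, C3a = ring C1, C4 = ring C2; formed in the flask in step 6) | O=C1C=C2C(=O)C=C(CO[Si](C(C)C)(C(C)C)C(C)C)[C@@H](O)[C@H]2O1 | intermediate
9 | (7R,7aS)-7-{[tert-butyl(dimethyl)silyl]oxy}-6-({[tri(propan-2-yl)silyl]oxy}methyl)-7,7a-dihydro-1-benzofuran-2,4-dione | O=C1C=C2C(=O)C=C(CO[Si](C(C)C)(C(C)C)C(C)C)[C@@H](O[Si](C)(C)C(C)(C)C)[C@H]2O1 | intermediate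
10 | (3aR,7R,7aS)-7-{[tert-butyl(dimethyl)silyl]oxy}-6-({[tri(propan-2-yl)silyl]oxy}methyl)-3,3a,7,7a-tetrahydro-1-benzofuran-2,4-dione (cis-fused) | O=C1C[C@H]2C(=O)C=C(CO[Si](C(C)C)(C(C)C)C(C)C)[C@@H](O[Si](C)(C)C(C)(C)C)[C@H]2O1 | intermediate
11 | (3aS,7R,7aS)-7-{[tert-butyl(dimethyl)silyl]oxy}-6-({[tri(propan-2-yl)silyl]oxy}methyl)-2,3,3a,4,7,7a-hexahydro-1-benzofuran-2,4-diol (cis-fused; epimers at C2 and C4) | OC1C[C@H]2C(O)C=C(CO[Si](C(C)C)(C(C)C)C(C)C)[C@@H](O[Si](C)(C)C(C)(C)C)[C@H]2O1 | intermediate
12 | tert-butyl 2-bromopropanoate (racemic) | CC(Br)C(=O)OC(C)(C)C | starting material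
13 | (1-tert-butoxy-1-oxopropan-2-yl)triphenylphosphonium bromide (formed in the flask in step 9) | CC(C(=O)OC(C)(C)C)[P+](c1ccccc1)(c1ccccc1)c1ccccc1.[Br-] | intermediate
14 | tert-butyl 2-(triphenylphosphoranylidene)propanoate | CC(=P(c1ccccc1)(c1ccccc1)c1ccccc1)C(=O)OC(C)(C)C | intermediate
15 | tert-butyl (2E)-4-[(1S,5R,6S)-5-{[tert-butyl(dimethyl)silyl]oxy}-2,6-dihydroxy-4-({[tri(propan-2-yl)silyl]oxy}methyl)cyclohex-3-en-1-yl]-2-methylbut-2-enoate (epimers at C2) | C/C(=C\C[C@H]1C(O)C=C(CO[Si](C(C)C)(C(C)C)C(C)C)[C@@H](O[Si](C)(C)C(C)(C)C)[C@H]1O)C(=O)OC(C)(C)C | intermediate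
16 | tert-butyl (2E)-4-[(1R,5R,6S)-5-{[tert-butyl(dimethyl)silyl]oxy}-6-hydroxy-2-oxo-4-({[tri(propan-2-yl)silyl]oxy}methyl)cyclohex-3-en-1-yl]-2-methylbut-2-enoate | C/C(=C\C[C@H]1C(=O)C=C(CO[Si](C(C)C)(C(C)C)C(C)C)[C@@H](O[Si](C)(C)C(C)(C)C)[C@H]1O)C(=O)OC(C)(C)C | intermediate
17 | tert-butyl (2E)-4-[(1R,5R,6S)-5-{[tert-butyl(dimethyl)silyl]oxy}-6-hydroxy-3-iodo-2-oxo-4-({[tri(propan-2-yl)silyl]oxy}methyl)cyclohex-3-en-1-yl]-2-methylbut-2-enoate | C/C(=C\C[C@H]1C(=O)C(I)=C(CO[Si](C(C)C)(C(C)C)C(C)C)[C@@H](O[Si](C)(C)C(C)(C)C)[C@H]1O)C(=O)OC(C)(C)C | intermediate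
18 | (4-bromobut-1-yn-1-yl)trimethylsilane | C[Si](C)(C)C#CCCBr | starting material
19 | (R)-2-methyloxirane | C[C@@H]1CO1 | starting material
20 | [4-(trimethylsilyl)but-3-yn-1-yl]magnesium bromide (formed in the flask in step 13) | C[Si](C)(C)C#CCC[Mg]Br | intermediate
21 | (2R)-7-(trimethylsilyl)hept-6-yn-2-ol | C[C@@H](O)CCCC#C[Si](C)(C)C | intermediate
22 | tert-butyl(dimethyl){[(2R)-7-(trimethylsilyl)hept-6-yn-2-yl]oxy}silane | C[C@@H](O[Si](C)(C)C(C)(C)C)CCCC#C[Si](C)(C)C | intermediate
23 | tert-butyl[(2R)-hept-6-yn-2-yloxy]dimethylsilane | C[C@@H](O[Si](C)(C)C(C)(C)C)CCCC#C | intermediate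
24 | tert-butyl(dimethyl){[(2R,6E)-7-(tributylstannyl)hept-6-en-2-yl]oxy}silane | C[C@@H](O[Si](C)(C)C(C)(C)C)CCC/C=C/[Sn](CCCC)(CCCC)CCCC | intermediate
25 | tert-butyl (2E)-4-[(1R,5R,6S)-5-{[tert-butyl(dimethyl)silyl]oxy}-3-[(1E,6R)-6-{[tert-butyl(dimethyl)silyl]oxy}hept-1-en-1-yl]-6-hydroxy-2-oxo-4-({[tri(propan-2-yl)silyl]oxy}methyl)cyclohex-3-en-1-yl]-2-methylbut-2-enoate | C/C(=C\C[C@H]1C(=O)C(/C=C/CCC[C@@H](C)O[Si](C)(C)C(C)(C)C)=C(CO[Si](C(C)C)(C(C)C)C(C)C)[C@@H](O[Si](C)(C)C(C)(C)C)[C@H]1O)C(=O)OC(C)(C)C | intermediate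
26 | (2E)-4-[(1R,5R,6S)-5-{[tert-butyl(dimethyl)silyl]oxy}-3-[(1E,6R)-6-{[tert-butyl(dimethyl)silyl]oxy}hept-1-en-1-yl]-6-hydroxy-2-oxo-4-({[tri(propan-2-yl)silyl]oxy}methyl)cyclohex-3-en-1-yl]-2-methylbut-2-enoic acid | C/C(=C\C[C@H]1C(=O)C(/C=C/CCC[C@@H](C)O[Si](C)(C)C(C)(C)C)=C(CO[Si](C(C)C)(C(C)C)C(C)C)[C@@H](O[Si](C)(C)C(C)(C)C)[C@H]1O)C(=O)O | intermediate
27 | Pestallic acid I, (2E)-4-[(1R,5R,6S)-5,6-dihydroxy-3-[(1E,6R)-6-hydroxyhept-1-en-1-yl]-4-(hydroxymethyl)-2-oxocyclohex-3-en-1-yl]-2-methylbut-2-enoic acid | C/C(=C\C[C@H]1C(=O)C(/C=C/CCC[C@@H](C)O)=C(CO)[C@@H](O)[C@H]1O)C(=O)O | target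

**Totals**

Total step count: 19.
Longest linear sequence: 13 steps (1, 2, 4, 5, 6, 7, 8, 10, 11, 12, 17, 18, 19).

**Steps most likely to fail**

Step 6 (bears the label). The chiral ion pair may discriminate the two faces of the furanolate poorly in a ring closure, or turnover may be slow enough for deprotonation of the product at C6 and loss of the C5 oxygen (aromatisation) to compete. The fallback separates ring closure from absolute control and uses known chemistry. It sets out from 7: a catalytic amount of Et3N in CH2Cl2 at −20 °C (plain amine-mediated direct vinylogous aldol addition of a furan-2(5H)-one to an aldehyde, the cis relationship still set by the substrate) should give the racemic cis-hydroxy butenolide, that is 8 together with its (7S,7aR) enantiomer F1. Lipase-catalysed kinetic resolution (immobilised Candida antarctica lipase B, vinyl acetate, t-BuOMe, rt) is expected, by the empirical size rule for this lipase with the C4 side as the large group, to acetylate the unwanted enantiomer to the (7S,7aR) acetate F2 and to leave 8. After separation, 8 is silylated (TBSOTf, 2,6-lutidine, CH2Cl2, −78 °C) and the route is rejoined at 9.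

Step 7. Electron transfer to the cross-conjugated dienone may spill over into reductive loss of the lactone oxygen at C6 or into reduction of the second enone. The fallback replaces electron transfer by two hydride reductions and sets out from 9. Luche reduction (NaBH4, CeCl3·7H2O, MeOH, −78 °C) takes the ketone to the allylic alcohol F3, which removes the ene-dicarbonyl character. Conjugate reduction of the now ordinary butenolide with nickel boride (NiCl2·6H2O, NaBH4, MeOH, 0 °C), with hydride delivered to the convex face, should give the cis-fused saturated hydroxy lactone F4. Reduction with i-Bu2AlH (CH2Cl2, −78 °C) then gives lactol 11, where the route is rejoined.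

Step 12. Conjugate addition of pyridine to the hindered, fully substituted β-carbon C4 may be slow, and long exposure to the amine may erode the C1 centre or trigger retro-aldol cleavage of the β-hydroxy ketone. The fallback moves halogenation upstream, to a compound whose only C=C is the ring alkene, and uses addition–elimination instead of a nucleophile-triggered sequence. It sets out from 10: Br2 (CH2Cl2, −78 °C) adds across C3=C4 to give the dibromide F5, and Et3N removes HBr (the only available hydrogen is on C3) to give the bromo enone lactone F6. The main-route operations are then repeated: i-Bu2AlH gives the bromo lactol F7, Wittig reaction with 14 gives the bromo diol ester F8, and MnO2 gives the bromo enone ester F9. Stille coupling of F9 with 24 (Pd2(dba)3, AsPh3, CuI, NMP, 50 °C) rejoins the route at 25.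

Further compounds
F1 | step 6 | (7S,7aR)-7-hydroxy-6-({[tri(propan-2-yl)silyl]oxy}methyl)-7,7a-dihydro-1-benzofuran-2,4-dione (enantiomer of 8) | O=C1C=C2C(=O)C=C(CO[Si](C(C)C)(C(C)C)C(C)C)[C@H](O)[C@@H]2O1
F2 | step 6 | (7S,7aR)-2,4-dioxo-6-({[tri(propan-2-yl)silyl]oxy}methyl)-2,4,7,7a-tetrahydro-1-benzofuran-7-yl acetate | O=C1C=C2C(=O)C=C(CO[Si](C(C)C)(C(C)C)C(C)C)[C@H](OC(C)=O)[C@@H]2O1
F3 | step 7 | (7R,7aS)-7-{[tert-butyl(dimethyl)silyl]oxy}-4-hydroxy-6-({[tri(propan-2-yl)silyl]oxy}methyl)-7,7a-dihydro-1-benzofuran-2(4H)-one (epimers at C4) | O=C1C=C2C(O)C=C(CO[Si](C(C)C)(C(C)C)C(C)C)[C@@H](O[Si](C)(C)C(C)(C)C)[C@H]2O1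
F4 | step 7 | (3aS,7R,7aS)-7-{[tert-butyl(dimethyl)silyl]oxy}-4-hydroxy-6-({[tri(propan-2-yl)silyl]oxy}methyl)-3a,4,7,7a-tetrahydro-1-benzofuran-2(3H)-one (cis-fused; epimers at C4) | O=C1C[C@H]2C(O)C=C(CO[Si](C(C)C)(C(C)C)C(C)C)[C@@H](O[Si](C)(C)C(C)(C)C)[C@H]2O1
F5 | step 12 | 5,6-dibromide of 10 (bromine on benzofuranone C5 and C6, configuration at these two carbons not defined, other centres as in 10) | O=C1C[C@H]2C(=O)C(Br)C(Br)(CO[Si](C(C)C)(C(C)C)C(C)C)[C@@H](O[Si](C)(C)C(C)(C)C)[C@H]2O1
F6 | step 12 | (3aR,7R,7aS)-5-bromo-7-{[tert-butyl(dimethyl)silyl]oxy}-6-({[tri(propan-2-yl)silyl]oxy}methyl)-3,3a,7,7a-tetrahydro-1-benzofuran-2,4-dione | O=C1C[C@H]2C(=O)C(Br)=C(CO[Si](C(C)C)(C(C)C)C(C)C)[C@@H](O[Si](C)(C)C(C)(C)C)[C@H]2O1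
F7 | step 12 | 5-bromo analogue of lactol 11 (epimers at C2 and C4, other centres as in 11) | OC1C[C@H]2C(O)C(Br)=C(CO[Si](C(C)C)(C(C)C)C(C)C)[C@@H](O[Si](C)(C)C(C)(C)C)[C@H]2O1
F8 | step 12 | 3-bromo analogue of diol ester 15 (bromine on ring C3, epimers at C2, other centres as in 15) | C/C(=C\C[C@H]1C(O)C(Br)=C(CO[Si](C(C)C)(C(C)C)C(C)C)[C@@H](O[Si](C)(C)C(C)(C)C)[C@H]1O)C(=O)OC(C)(C)C
F9 | step 12 | tert-butyl (2E)-4-[(1R,5R,6S)-3-bromo-5-{[tert-butyl(dimethyl)silyl]oxy}-6-hydroxy-2-oxo-4-({[tri(propan-2-yl)silyl]oxy}methyl)cyclohex-3-en-1-yl]-2-methylbut-2-enoate | C/C(=C\C[C@H]1C(=O)C(Br)=C(CO[Si](C(C)C)(C(C)C)C(C)C)[C@@H](O[Si](C)(C)C(C)(C)C)[C@H]1O)C(=O)OC(C)(C)C
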